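Amounts of target, in percent of the starting material charged, lie close in your two runs: at 2.50 min oak stands at 10.8% and alder at 11.4%, with 2.22 times oak's charge in alder, so here is the quick number you asked for, reckoned in powers of ten.

all flasks: free catalyst 20 mM

| run | starting material | coupling partner | remark | time |
|---|---|---|---|---|
| oak | 0.54 M | 1.6 M | run made earlier |  |
| alder | 1.2 M | 1.6 M | run made earlier |  |
| flask | 0.80 M | 1.60 M |  | 2.0 min |

| run | time / min | target / % | starting material / % |
|---|---|---|---|
| oak | 0.167 | 1.5 | 97.6 |
| oak | 0.500 | 3.8 | 96.0 |
| oak | 0.833 | 5.9 | 93.1 |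
| oak | 1.33 | 7.9 | 90.4 |
| oak | 2.00 | 9.5 | 88.1 |
| oak | 2.50 | 10.8 | 86.2 |
| alder | 0.200 | 0.6 | 97.9 |
| alder | 0.333 | 2.6 | 96.2 |
| alder | 0.500 | 4.7 | 96.0 |
| alder | 0.833 | 5.2 | 93.1 |
| alder | 1.33 | 6.4 | 92.3 |
| alder | 2.50 | 11.4 | 86.4 |

(standard deviation of a reading: 0.5 percentage points)

- amount of target in percent of the starting material charged, at 6.0 s, 30 s and 2.0 min

- the analysis behind the earlier runs scatters by 0.5 percentage points, standard deviation

From those two readings we take

m = log10(11.4% / 10.8%) / log10(1.2 M / 0.54 M) = 0.0677

and call m the percent exponent, the rise in log10 of the target percent at a fixed time per unit rise in log10 of the charge of starting material. At m = 0 the percent curve does not move with the charge, which is pseudo-first-order behaviour in starting material. The scatter on each reading puts about 0.0820 on m, so our m is smaller than its own uncertainty. Scaling oak's reading at 2.00 min to the flask's charge, we commit to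

P = 9.5% × (0.80 M / 0.54 M)^m = 9.76%

and the same step on oak at 30 s gives 3.90%. Neither run was read as early as 6.0 s, so there we have no number of our own.

Your forecast says 0.9% at 6.0 s, 4.2% at 30 s and 9.3% at 2.0 min, on the ground that the flask “should follow the same percent curve”. Our figure at 2.0 min stands 0.46 percentage points above yours.

The flask gives 0.859% at 6.0 s, 3.86% at 30 s and 9.68% at 2.0 min, so your forecast is right within the tolerance.

    starting material + free catalyst ⇌ catalyst intermediate A (K = 0.240 /M, k = 0.200 /M/s)
    coupling partner + catalyst intermediate A → catalyst intermediate B (k = 0.450 /M/s)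
    catalyst intermediate B ⇌ free catalyst + target (K = 44.0 M, k = 48.0 /s)
    target ⇌ isomer of the product (K = 1.70, k = 0.00360 /s)
    2 free catalyst ⇌ resting dimer (K = 83.0 /M, k = 0.410 /M/s)

Against oak's reading, the flask's value at 2.0 min gives m = 0.0478, and m carried from the flask at 30 s to alder's charge gives 3.97% against alder's reading of 4.7%. At 0.200 min catalyst intermediate A held 8.00% of the flask's catalyst, free catalyst 78.2% and the resting dimer 13.6%. By 2.00 min free catalyst had fallen to 45.5% and the resting dimer had risen to 50.1%, while target was still made 2.40 times faster, net, than it was used up, and the isomer of the product stood at 2.33% of the starting material charged.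

The earlier runs and the new flask stem from a simulated flask on assumed constants.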